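## The problem

CNP0018313.0 (30) is a linear phloroglucinol pentamer. Its five benzene rings, lettered A to E from the 3,5-dihydroxyphenoxy end, are joined only by four diaryl ether bonds: A5–O–B1, B6–O–C1, C4–O–D1 and D6–O–E1. The molecule has no stereocentre and no configurationally stable axis, so the difficulty is purely regiochemical: eleven hydroxyls and four ether oxygens must be placed on rings that differ only in substitution pattern. The carbons B1, C1, D1 and E1 each lie between two ortho oxygens, so every phenol that must be arylated there is hindered and electron-rich. Rings B, C and D accept an ortho or para formyl group on the electrophilic partner, because that carbon is oxygenated in the target and the aldehyde can later become a phenol. Ring A does not, since the carbons ortho and para to A5 carry only hydrogen. The free polyphenol is oxidised by air under base and its rings are attacked by halogens, peracids and carbocations, so all hydroxyls travel as ethers until the last step. The enabling feature is the 1,3,5-pattern of ring A: A1–A2–A3–A4 with oxygen on A1 and A3 maps onto a 1,1-dialkoxy-3-silyloxybutadiene, and A5–A6 with the ether oxygen on A5 maps onto an aryloxyalkyne, so ring A can be built around the B1 oxygen.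

## Retrosynthesis

Target 30 is traced back to 3-methoxy-5-(aryloxy)phenol 29 by cutting ten O–methyl bonds. Methyl ethers are chosen because they survive carbonate bases, peroxide, butyllithium, heat and hydrogenation, and add little bulk to the crowded ethers. The forward reaction must cleave ten ethers without touching the four diaryl ethers.

Phenol 29 is traced back to benzyl ester 27 by restoring a carboxyl group on A6. The ester is a removable activator for the ring-forming step. A benzyl ester is preferred to a methyl ester because a benzoate with two ortho oxygens and a para hydroxyl resists saponification. Hydrogenolysis frees acid 28, and such 2,4,6-trioxygenated benzoic acids lose carbon dioxide under mild acid.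

Ester 27 is cut at A4–A5 and A6–A1 into benzyl 3-aryloxypropiolate 21 and diene 24. The neighbouring cut, the A5–O bond, would require arylation of the crowded phenol 16 with an unactivated ring A halide. The chosen cut lets the B1 oxygen enter as a substituent on an sp carbon. The precursor 21 contains only four rings and a three-carbon chain. The forward reaction must place methoxy, hydroxy and aryloxy on A1, A3 and A5.

Propiolate 21 is cut at the alkyne–carbonyl bond and the O–C(sp) bond, leading through dichlorovinyl ether 18 to phenol 16 and trichloroethylene 17. The hindered phenoxide attacks a linear two-carbon electrophile, which is far less demanding than an aryl halide. Elimination and chlorine–lithium exchange give acetylide 20, which is acylated.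

Diene 24 comes from enone 23 by silylation at the methyl group, and 23 from 1,1-dimethoxyethene 22 by C-acylation. Both are short, known operations on small molecules.

Phenol 16 is cut at the B6–O bond into phenol 13 and 2-fluoro-4,6-dimethoxybenzaldehyde 6, by way of aldehyde 14. The formyl group at B1 activates the fluorine at B6 and afterwards becomes the B1 oxygen. Both methoxy groups of 6 are meta to fluorine and do not deactivate the substitution. Aldehyde 6 comes from 1-fluoro-3,5-dimethoxybenzene 4 by formylation.

Phenol 13 is cut at the C4–O bond into phenol 9 and 4-bromo-2,6-dimethoxybenzaldehyde 10, by way of aldehyde 11. Ring C is the only ring whose two ether oxygens are para, so the activating formyl group sits para to the leaving group and later becomes the C1 oxygen. The bromide is chosen because it is a catalogue compound with unambiguous regiochemistry, and it asks for copper catalysis.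

Phenol 9 is cut at the D6–O bond into 2,4,6-trimethoxyphenol 3 and a second molecule of 6, by way of aldehyde 7. Phenol 3 comes from 2,4,6-trimethoxybenzaldehyde 1 by oxidation.

## Roads not taken

Alternative 1: Ring B would be cut at B4–B5 and traced to the racemic cyclobutenone A1, which carries the ring C oxygen on a vinyl carbon. On heating, A1 should open to a dienylketene and reclose onto the vinyl terminus to give hydroquinone A2. The merits are real: the 1,2,3,5 pattern of ring B is fixed by a pericyclic step, the conditions are neutral, and the B6–O–C1 ether is carried in, not made by arylation. The weak points lie after the key step. A2 has two free phenols, at B1 and B4, that must be differentiated. The B1 oxygen must then be arylated by ring A, which is the crowded ether the chosen plan avoids arylating. Rings D and E would have to be attached through the unhindered C4 oxygen to a D1 carbon flanked by two oxygens, for which no activated substitution exists. A1 is not a catalogue compound, and its assembly adds organometallic steps. In regiochemical certainty for ring B this road is as good as the chosen plan. The chosen plan makes ring B in two well-known steps from 6 and keeps its ring-forming step for the ether that activated substitution cannot make.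

Alternative 2: Ring E would be cut at E2–E3 and E5–E6 into aryloxymalonate A3 and dimethyl 3-oxopentanedioate A4. A double Claisen condensation should give the trihydroxyisophthalate A5. The merits are cheap three-carbon components, formation of the E1–O–D6 ether by simple alkylation, and a ring E that arrives as the free triol. The weak points are several. Ring E is the one ring that can be had in one step from a catalogue aldehyde (1 to 3). The cross-condensation must outrun self-condensation of A4. Two ester groups must be removed while three phenols are free, and those phenols then need protection for later steps. The hardest ether, A5–O–B1, is left untouched. In cost of the ring E carbons this road is better. The chosen plan sets against it a one-step ring E and a key step aimed at the bond that has no conventional solution.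

Alternative 3: Ring D would be cut at D2–D3 and D4–D5 into the racemic bis(aryloxy)cyclobutenone A6 and ethoxyacetylene A7. A Danheiser benzannulation should give the ring C–D–E trimer phenol A8 with both diaryl ether oxygens of ring D already in place. This is more convergent than the chosen plan for the most congested ring: one step does what steps 3 to 6 below do in four. The weak points are in the precursor. A6 has an aryloxy group on its sp3 carbon, β to the carbonyl, and is not an established class. Placing two different aryloxy groups regioselectively on the four-membered ring is itself unsolved. The derived vinylketene could lose aryloxide. Rings B and A would still have to be added, including the crowded A–B ether. The chosen plan sets against the better convergence of this road its use of catalogue building blocks and repeated two-step cycles, with a single untested step.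

Key step: step 13

Remark: Ar denotes the permethylated ring B–C–D–E residue of phenol 16 (16 = ArOH); 4-bromo-2,6-dimethoxybenzaldehyde 10 and 1,1-dimethoxyethene 22 are taken to be catalogue compounds.

## Steps

Step 1
Reactants: 1 2,4,6-trimethoxybenzaldehyde
Product: 3 2,4,6-trimethoxyphenol, via 2,4,6-trimethoxyphenyl formate 2 (not isolated)
Conditions: H2O2 (30% aq), H2SO4 (cat.), MeOH, rt
Reagents that add atoms: hydrogen peroxide, OO
Why: Acid-catalysed Dakin (Baeyer–Villiger-type) oxidation; the electron-rich, doubly ortho-oxygenated aryl group migrates in the peroxide adduct and the formate is methanolysed in the same pot, with no peracid present to attack the ring.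

Step 2
Reactants: 4 1-fluoro-3,5-dimethoxybenzene
Product: 6 2-fluoro-4,6-dimethoxybenzaldehyde, via iminium chloride 5 (not isolated)
Conditions: POCl3, DMF, 0 → 80 °C; then aq NaOH
Reagents that add atoms: N,N-dimethylformamide, CN(C)C=O; water, O
Why: Vilsmeier–Haack formylation; attack para to one methoxy and ortho to the other should dominate over attack between the two methoxy groups, as with other 5-substituted 1,3-dimethoxybenzenes, and the minor regioisomer is removed by crystallisation or chromatography.

Step 3
Reactants: 3 2,4,6-trimethoxyphenol; 6 2-fluoro-4,6-dimethoxybenzaldehyde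
Product: 7 2,4-dimethoxy-6-(2,4,6-trimethoxyphenoxy)benzaldehyde
Conditions: Cs2CO3, DMSO, 110 °C
Reagents that add atoms: none
Why: Nucleophilic aromatic substitution of fluoride activated by the ortho formyl group; both methoxy groups are meta to fluorine and do not enrich the carbon attacked, and fluoride displacement tolerates a phenoxide with two ortho substituents.

Step 4
Reactants: 7 2,4-dimethoxy-6-(2,4,6-trimethoxyphenoxy)benzaldehyde
Product: 9 2,4-dimethoxy-6-(2,4,6-trimethoxyphenoxy)phenol, via dimer aryl formate 8 (not isolated)
Conditions: H2O2 (30% aq), H2SO4 (cat.), MeOH–CH2Cl2, rt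
Reagents that add atoms: hydrogen peroxide, OO
Why: Acid-catalysed Dakin oxidation as in step 1; the aldehyde has two ortho oxygens, which favours aryl migration, and the diaryl ether is inert to dilute acid and peroxide.

Step 5
Reactants: 9 2,4-dimethoxy-6-(2,4,6-trimethoxyphenoxy)phenol; 10 4-bromo-2,6-dimethoxybenzaldehyde
Product: 11 4-[2,4-dimethoxy-6-(2,4,6-trimethoxyphenoxy)phenoxy]-2,6-dimethoxybenzaldehyde
Conditions: CuI (10 mol %), picolinic acid (20 mol %), K3PO4, DMSO, 90 °C
Reagents that add atoms: none
Why: Ullmann-type diaryl ether coupling; the bromide is unhindered and activated by the para formyl group, and the copper–picolinate system is known to couple phenols bearing two ortho substituents.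

Step 6
Reactants: 11 4-[2,4-dimethoxy-6-(2,4,6-trimethoxyphenoxy)phenoxy]-2,6-dimethoxybenzaldehyde
Product: 13 4-[2,4-dimethoxy-6-(2,4,6-trimethoxyphenoxy)phenoxy]-2,6-dimethoxyphenol, via trimer aryl formate 12 (not isolated)
Conditions: H2O2 (30% aq), H2SO4 (cat.), MeOH–CH2Cl2, rt
Reagents that add atoms: hydrogen peroxide, OO
Why: Acid-catalysed Dakin oxidation; the 2,6-dimethoxy-4-aryloxyphenyl group is a good migrating group and the formate is cleaved by methanol in situ.

Step 7
Reactants: 13 4-[2,4-dimethoxy-6-(2,4,6-trimethoxyphenoxy)phenoxy]-2,6-dimethoxyphenol; 6 2-fluoro-4,6-dimethoxybenzaldehyde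
Product: 14 2-{4-[2,4-dimethoxy-6-(2,4,6-trimethoxyphenoxy)phenoxy]-2,6-dimethoxyphenoxy}-4,6-dimethoxybenzaldehyde
Conditions: Cs2CO3, DMSO, 120 °C
Reagents that add atoms: none
Why: Nucleophilic aromatic substitution of the same type as step 3; the nucleophile is again a 2,6-dimethoxyphenoxide and the electrophile is identical.

Step 8
Reactants: 14 2-{4-[2,4-dimethoxy-6-(2,4,6-trimethoxyphenoxy)phenoxy]-2,6-dimethoxyphenoxy}-4,6-dimethoxybenzaldehyde
Product: 16 2-{4-[2,4-dimethoxy-6-(2,4,6-trimethoxyphenoxy)phenoxy]-2,6-dimethoxyphenoxy}-4,6-dimethoxyphenol (ArOH), via tetramer aryl formate 15 (not isolated)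
Conditions: H2O2 (30% aq), H2SO4 (cat.), MeOH–CH2Cl2, rt
Reagents that add atoms: hydrogen peroxide, OO
Why: Acid-catalysed Dakin oxidation as in steps 4 and 6; it converts the activating formyl group into the B1 oxygen that will carry ring A.

Step 9
Reactants: 16 ArOH; 17 trichloroethylene
Product: 18 (E)-1,2-dichloroethenyl Ar ether (ArO–CCl=CHCl)
Conditions: K2CO3, DMF, 70 °C
Reagents that add atoms: none
Why: Base-mediated addition of a phenoxide to dichloroacetylene formed in situ from trichloroethylene, a known route to aryl dichlorovinyl ethers; anti addition of oxygen and hydrogen gives the E isomer, and the linear electrophile is easily reached by the hindered phenoxide.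

Step 10
Reactants: 18 (E)-1,2-dichloroethenyl Ar ether
Product: 21 benzyl 3-(ArO)prop-2-ynoate, via chloroethynyl Ar ether 19 (not isolated), via lithium aryloxyethynide 20 (not isolated)
Conditions: n-BuLi (2.2 equiv), THF, −78 → −40 °C; then cannulate into BnOCOCl, THF, −78 °C
Reagents that add atoms: benzyl chloroformate, O=C(Cl)OCc1ccccc1
Why: Dehydrochlorination to the chloroalkyne followed by chlorine–lithium exchange is the standard route from dichlorovinyl ethers to lithium alkoxyacetylides; acylation with a chloroformate by inverse addition at low temperature gives the push–pull ynoate and limits a second addition.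

Step 11
Reactants: 22 1,1-dimethoxyethene
Product: 23 4,4-dimethoxybut-3-en-2-one
Conditions: AcCl (1 equiv), 22 (2 equiv), Et2O, 0 °C → rt
Reagents that add atoms: acetyl chloride, CC(Cl)=O
Why: C-acylation of a ketene acetal by an acid chloride; the second equivalent of the ketene acetal takes up the hydrogen chloride, so no amine base is present to convert acetyl chloride into ketene.

Step 12
Reactants: 23 4,4-dimethoxybut-3-en-2-one
Product: 24 1,1-dimethoxy-3-(trimethylsilyloxy)buta-1,3-diene
Conditions: Me3SiCl, Et3N, ZnCl2 (cat.), toluene, rt → 40 °C; distil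
Reagents that add atoms: chlorotrimethylsilane, C[Si](C)(C)Cl
Why: Silyl enol ether formation from a methyl ketone under amine and ZnCl2 catalysis, the usual preparation of 2-silyloxydienes; the methyl group is the only enolisable position.

Step 13
Reactants: 21 benzyl 3-(ArO)prop-2-ynoate; 24 1,1-dimethoxy-3-(trimethylsilyloxy)buta-1,3-diene
Product: 27 benzyl 4-hydroxy-2-methoxy-6-(ArO)benzoate, via cyclohexadiene cycloadduct 25 (not isolated), via aryl trimethylsilyl ether 26 (not isolated)
Conditions: 24 (3 equiv), toluene, 80 → 110 °C, sealed tube; then 1 M HCl, THF, rt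
Reagents that add atoms: none
Why: Proposed new method: the closest known reaction type is the Diels–Alder addition and aromatisation of 1,1-dialkoxy-3-silyloxybutadienes with propiolate and acetylenedicarboxylate esters to give resorcinol monoethers, and what is new is a dienophile whose β-carbon carries an aryloxy donor. The reaction is expected to run as a strongly polarised, probably stepwise (4+2) process: the CH2 terminus of 24, the nucleophilic end of both the silyl enol ether and the vinylogous ketene acetal, adds to the β-carbon of 21 (bond A4–A5) to give an allenoate and a dimethoxycarbenium ion. Ring A then closes by attack of the ester-bearing α-carbon on that carbenium carbon (bond A6–A1), a six-membered exo closure that completes cycloadduct 25. Only A1 and A4 are sp3 in 25, so aromatisation can occur in one way only, by loss of methanol across A1 and A4 to give 26, and the acidic work-up removes the silyl group to give 27; the aryloxy group sits on an sp2 carbon throughout and stays. No stereocentre is formed. The selectivity needed is regiochemical and is secured by both partners: the ester makes the aryloxy-bearing carbon the only electrophilic alkyne carbon, and the diene is nucleophilic only at CH2, which puts methoxy, hydroxy and aryloxy on A1, A3 and A5. The aryloxy oxygen of 21 is a weak donor because its lone pairs are shared with ring B, so the alkyne should remain electrophilic enough for the very electron-rich diene at 80–110 °C.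

Step 14
Reactants: 27 benzyl 4-hydroxy-2-methoxy-6-(ArO)benzoate
Product: 29 3-methoxy-5-(ArO)phenol, via benzoic acid 28 (not isolated)
Conditions: H2 (1 atm), Pd/C, EtOAc–MeOH, rt; filter; then CF3CO2H, CH2Cl2, rt → 40 °C
Reagents that add atoms: none
Why: Hydrogenolysis of the benzyl ester under neutral conditions, then acid-promoted protodecarboxylation; a benzoic acid with oxygen on both ortho carbons and the para carbon is protonated at the ipso carbon and loses carbon dioxide readily.

Step 15
Reactants: 29 3-methoxy-5-(ArO)phenol
Product: 30 5-{2,4-dihydroxy-6-[2,6-dihydroxy-4-(2,4-dihydroxy-6-(2,4,6-trihydroxyphenoxy)phenoxy)phenoxy]phenoxy}benzene-1,3-diol (CNP0018313.0)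
Conditions: BBr3 (20 equiv), CH2Cl2, −78 °C → rt; then MeOH, H2O, 0 °C, under argon; reversed-phase or Sephadex LH-20 purification
Reagents that add atoms: none
Why: Lewis-acid cleavage of aryl methyl ethers by BBr3, which leaves diaryl ethers intact; a large excess is used because ten ethers and eleven oxygens bind boron.

## Compound list

1 | 2,4,6-trimethoxybenzaldehyde | COc1cc(OC)c(C=O)c(OC)c1 | starting material
2 | 2,4,6-trimethoxyphenyl formate | COc1cc(OC)c(OC=O)c(OC)c1 | intermediate
3 | 2,4,6-trimethoxyphenol | COc1cc(OC)c(O)c(OC)c1 | intermediate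
4 | 1-fluoro-3,5-dimethoxybenzene | COc1cc(F)cc(OC)c1 | starting material
5 | N-[(2-fluoro-4,6-dimethoxyphenyl)methylidene]-N-methylmethanaminium chloride | C[N+](C)=Cc1c(F)cc(OC)cc1OC.[Cl-] | intermediate
6 | 2-fluoro-4,6-dimethoxybenzaldehyde | COc1cc(F)c(C=O)c(OC)c1 | intermediate
7 | 2,4-dimethoxy-6-(2,4,6-trimethoxyphenoxy)benzaldehyde | COc1cc(OC)c(C=O)c(Oc2c(OC)cc(OC)cc2OC)c1 | intermediate
8 | 2,4-dimethoxy-6-(2,4,6-trimethoxyphenoxy)phenyl formate | COc1cc(OC)c(OC=O)c(Oc2c(OC)cc(OC)cc2OC)c1 | intermediate
9 | 2,4-dimethoxy-6-(2,4,6-trimethoxyphenoxy)phenol | COc1cc(OC)c(O)c(Oc2c(OC)cc(OC)cc2OC)c1 | intermediate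
10 | 4-bromo-2,6-dimethoxybenzaldehyde | COc1cc(Br)cc(OC)c1C=O | starting material
11 | 4-[2,4-dimethoxy-6-(2,4,6-trimethoxyphenoxy)phenoxy]-2,6-dimethoxybenzaldehyde | COc1cc(Oc2c(OC)cc(OC)cc2Oc2c(OC)cc(OC)cc2OC)cc(OC)c1C=O | intermediate
12 | 4-[2,4-dimethoxy-6-(2,4,6-trimethoxyphenoxy)phenoxy]-2,6-dimethoxyphenyl formate | COc1cc(Oc2c(OC)cc(OC)cc2Oc2c(OC)cc(OC)cc2OC)cc(OC)c1OC=O | intermediate
13 | 4-[2,4-dimethoxy-6-(2,4,6-trimethoxyphenoxy)phenoxy]-2,6-dimethoxyphenol | COc1cc(Oc2c(OC)cc(OC)cc2Oc2c(OC)cc(OC)cc2OC)cc(OC)c1O | intermediate
14 | 2-{4-[2,4-dimethoxy-6-(2,4,6-trimethoxyphenoxy)phenoxy]-2,6-dimethoxyphenoxy}-4,6-dimethoxybenzaldehyde | O=Cc1c(OC)cc(OC)cc1Oc1c(OC)cc(Oc2c(OC)cc(OC)cc2Oc2c(OC)cc(OC)cc2OC)cc1OC | intermediate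
15 | 2-{4-[2,4-dimethoxy-6-(2,4,6-trimethoxyphenoxy)phenoxy]-2,6-dimethoxyphenoxy}-4,6-dimethoxyphenyl formate | O=COc1c(OC)cc(OC)cc1Oc1c(OC)cc(Oc2c(OC)cc(OC)cc2Oc2c(OC)cc(OC)cc2OC)cc1OC | intermediate
16 | 2-{4-[2,4-dimethoxy-6-(2,4,6-trimethoxyphenoxy)phenoxy]-2,6-dimethoxyphenoxy}-4,6-dimethoxyphenol (ArOH) | Oc1c(OC)cc(OC)cc1Oc1c(OC)cc(Oc2c(OC)cc(OC)cc2Oc2c(OC)cc(OC)cc2OC)cc1OC | intermediate
17 | trichloroethylene | ClC=C(Cl)Cl | starting material
18 | (E)-1,2-dichloroethenyl Ar ether | Cl/C=C(/Cl)Oc1c(OC)cc(OC)cc1Oc1c(OC)cc(Oc2c(OC)cc(OC)cc2Oc2c(OC)cc(OC)cc2OC)cc1OC | intermediate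
19 | chloroethynyl Ar ether | ClC#COc1c(OC)cc(OC)cc1Oc1c(OC)cc(Oc2c(OC)cc(OC)cc2Oc2c(OC)cc(OC)cc2OC)cc1OC | intermediate
20 | lithium 2-(ArO)ethynide | [Li]C#COc1c(OC)cc(OC)cc1Oc1c(OC)cc(Oc2c(OC)cc(OC)cc2Oc2c(OC)cc(OC)cc2OC)cc1OC | intermediate
21 | benzyl 3-(ArO)prop-2-ynoate | O=C(OCc1ccccc1)C#COc1c(OC)cc(OC)cc1Oc1c(OC)cc(Oc2c(OC)cc(OC)cc2Oc2c(OC)cc(OC)cc2OC)cc1OC | intermediate
22 | 1,1-dimethoxyethene | C=C(OC)OC | starting material
23 | 4,4-dimethoxybut-3-en-2-one | CC(=O)C=C(OC)OC | intermediate
24 | 1,1-dimethoxy-3-(trimethylsilyloxy)buta-1,3-diene | COC(OC)=CC(=C)O[Si](C)(C)C | intermediate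
25 | benzyl 6,6-dimethoxy-2-(ArO)-4-(trimethylsilyloxy)cyclohexa-1,4-diene-1-carboxylate | COC1(OC)C=C(O[Si](C)(C)C)CC(Oc2c(OC)cc(OC)cc2Oc2c(OC)cc(Oc3c(OC)cc(OC)cc3Oc3c(OC)cc(OC)cc3OC)cc2OC)=C1C(=O)OCc1ccccc1 | intermediate
26 | benzyl 2-methoxy-6-(ArO)-4-(trimethylsilyloxy)benzoate | COc1cc(O[Si](C)(C)C)cc(Oc2c(OC)cc(OC)cc2Oc2c(OC)cc(Oc3c(OC)cc(OC)cc3Oc3c(OC)cc(OC)cc3OC)cc2OC)c1C(=O)OCc1ccccc1 | intermediate
27 | benzyl 4-hydroxy-2-methoxy-6-(ArO)benzoate | COc1cc(O)cc(Oc2c(OC)cc(OC)cc2Oc2c(OC)cc(Oc3c(OC)cc(OC)cc3Oc3c(OC)cc(OC)cc3OC)cc2OC)c1C(=O)OCc1ccccc1 | intermediate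
28 | 4-hydroxy-2-methoxy-6-(ArO)benzoic acid | COc1cc(O)cc(Oc2c(OC)cc(OC)cc2Oc2c(OC)cc(Oc3c(OC)cc(OC)cc3Oc3c(OC)cc(OC)cc3OC)cc2OC)c1C(=O)O | intermediate
29 | 3-methoxy-5-(ArO)phenol | COc1cc(O)cc(Oc2c(OC)cc(OC)cc2Oc2c(OC)cc(Oc3c(OC)cc(OC)cc3Oc3c(OC)cc(OC)cc3OC)cc2OC)c1 | intermediate
30 | 5-{2,4-dihydroxy-6-[2,6-dihydroxy-4-(2,4-dihydroxy-6-(2,4,6-trihydroxyphenoxy)phenoxy)phenoxy]phenoxy}benzene-1,3-diol (CNP0018313.0) | Oc1cc(O)cc(Oc2c(O)cc(O)cc2Oc2c(O)cc(Oc3c(O)cc(O)cc3Oc3c(O)cc(O)cc3O)cc2O)c1 | target

## Step count and risk

Total steps: 15. Longest linear sequence: 12 steps (steps 1, 3 to 10 and 13 to 15, from 1 to 30). Steps 2, 11 and 12 are side branches.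

Step 13 (key step, proposed new method). The push–pull alkyne may react too slowly, so that the diene is lost to desilylation or oligomerisation first. In a stepwise pathway the intermediate may also expel the tetramer phenoxide from the alkyne terminus (addition–elimination) without closing the ring. The fallback uses known chemistry and builds ring A on the B1 oxygen by activated substitution with a formyl group as the removable activator. It sets out from 16, which is coupled with 6 under the conditions of step 7 to give 2-(ArO)-4,6-dimethoxybenzaldehyde F1. Pinnick oxidation (NaClO2, NaH2PO4, 2-methylbut-2-ene, t-BuOH–H2O) gives 2-(ArO)-4,6-dimethoxybenzoic acid F2. Protodecarboxylation in CF3CO2H gives 1-(ArO)-3,5-dimethoxybenzene F3, and BBr3 cleavage of its eleven methyl ethers returns to the route at 30.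

Step 5. Coordination of the doubly ortho-substituted phenoxide to copper and the C–O bond-forming step may be slow, which leaves time for hydrodebromination of 10. The fallback replaces the catalysed coupling by an uncatalysed fluoride displacement. It sets out from 9, which is heated with Cs2CO3 in DMSO and 4-fluoro-2,6-dimethoxybenzaldehyde F4, and it returns at 11. F4 is expected as the minor regioisomer of the formylation of 4 in step 2 and can be kept from that separation.

Step 10. Excess butyllithium may metalate ring positions between two oxygens, and the acetylide may add a second time to the acylated product. The fallback separates alkyne formation from carboxylation. It sets out from 18, which is treated with n-BuLi and quenched with water to give ethynyl Ar ether F5; any ring-lithiated material is protonated harmlessly at this point. Copper-catalysed carboxylation (CuI, Cs2CO3, CO2 at 1 atm, DMF) gives caesium 3-(ArO)prop-2-ynoate F6, which is alkylated in the same pot with benzyl bromide to return at 21.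

Step 15. Cleavage of the last of the ten ethers may stall through boron chelation between neighbouring oxygens, and the free polyphenol may be lost to air oxidation during isolation. The fallback isolates the product through a stable derivative. It sets out from 29, which is treated with BBr3 as before; the crude product is acetylated (Ac2O, pyridine) to the undecaacetate of 30 F7 and purified on silica. Acid-catalysed methanolysis (HCl in MeOH, under argon) returns at 30.

## Further compounds

F1 | step 13 | 2-(ArO)-4,6-dimethoxybenzaldehyde | O=Cc1c(OC)cc(OC)cc1Oc1c(OC)cc(OC)cc1Oc1c(OC)cc(Oc2c(OC)cc(OC)cc2Oc2c(OC)cc(OC)cc2OC)cc1OC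
F2 | step 13 | 2-(ArO)-4,6-dimethoxybenzoic acid | OC(=O)c1c(OC)cc(OC)cc1Oc1c(OC)cc(OC)cc1Oc1c(OC)cc(Oc2c(OC)cc(OC)cc2Oc2c(OC)cc(OC)cc2OC)cc1OC
F3 | step 13 | 1-(ArO)-3,5-dimethoxybenzene | COc1cc(OC)cc(Oc2c(OC)cc(OC)cc2Oc2c(OC)cc(Oc3c(OC)cc(OC)cc3Oc3c(OC)cc(OC)cc3OC)cc2OC)c1
F4 | step 5 | 4-fluoro-2,6-dimethoxybenzaldehyde | COc1cc(F)cc(OC)c1C=O
F5 | step 10 | ethynyl Ar ether | C#COc1c(OC)cc(OC)cc1Oc1c(OC)cc(Oc2c(OC)cc(OC)cc2Oc2c(OC)cc(OC)cc2OC)cc1OC
F6 | step 10 | caesium 3-(ArO)prop-2-ynoate | [Cs+].[O-]C(=O)C#COc1c(OC)cc(OC)cc1Oc1c(OC)cc(Oc2c(OC)cc(OC)cc2Oc2c(OC)cc(OC)cc2OC)cc1OC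
F7 | step 15 | undecaacetate of 30 | CC(=O)Oc1cc(OC(C)=O)cc(Oc2c(OC(C)=O)cc(OC(C)=O)cc2Oc2c(OC(C)=O)cc(Oc3c(OC(C)=O)cc(OC(C)=O)cc3Oc3c(OC(C)=O)cc(OC(C)=O)cc3OC(C)=O)cc2OC(C)=O)c1
A1 | alternative 1 | 4-[1-(4-benzyloxy-2,6-dimethoxyphenoxy)ethenyl]-4-hydroxy-3-isopropoxycyclobut-2-en-1-one (racemic) | O=C1C=C(OC(C)C)C1(O)C(=C)Oc1c(OC)cc(OCc2ccccc2)cc1OC
A2 | alternative 1 | 2-(4-benzyloxy-2,6-dimethoxyphenoxy)-6-isopropoxybenzene-1,4-diol | CC(C)Oc1cc(O)cc(Oc2c(OC)cc(OCc3ccccc3)cc2OC)c1O
A3 | alternative 2 | dimethyl 2-(2-benzyloxy-3,5-dimethoxyphenoxy)malonate | COC(=O)C(Oc1cc(OC)cc(OC)c1OCc1ccccc1)C(=O)OC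
A4 | alternative 2 | dimethyl 3-oxopentanedioate | COC(=O)CC(=O)CC(=O)OC
A5 | alternative 2 | dimethyl 5-(2-benzyloxy-3,5-dimethoxyphenoxy)-2,4,6-trihydroxyisophthalate | COC(=O)c1c(O)c(C(=O)OC)c(O)c(Oc2cc(OC)cc(OC)c2OCc2ccccc2)c1O
A6 | alternative 3 | 4-(4-benzyloxy-3,5-dimethoxyphenoxy)-3-(2,4,6-trimethoxyphenoxy)cyclobut-2-en-1-one (racemic) | O=C1C=C(Oc2c(OC)cc(OC)cc2OC)C1Oc1cc(OC)c(OCc2ccccc2)c(OC)c1
A7 | alternative 3 | ethoxyacetylene | CCOC#C
A8 | alternative 3 | 2-(4-benzyloxy-3,5-dimethoxyphenoxy)-5-ethoxy-3-(2,4,6-trimethoxyphenoxy)phenol | CCOc1cc(O)c(Oc2cc(OC)c(OCc3ccccc3)c(OC)c2)c(Oc2c(OC)cc(OC)cc2OC)c1
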